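## Retrosynthetic overview

1. Locants: the terpenoid part is numbered as a spiro[4.5]decane (C1 = O–CH, C2 = C–CH3, C5 = spiro C, C6 = vinylic CH, C7 = C–iPr, C10 = CH–CH3); C4′ is the benzylic CH(iBu). The two CHO groups come last (Vilsmeier), after debenzylation. The pyran ring comes from spiro ketone 17 and an o-quinone methide (hetero-Diels–Alder: C2–C4′ and O–C1). CH3 (C2) and H (C1) are then added across the chromene C1=C2 by cyclopropanation, acid opening and silane reduction.
2. Key disconnection: the cyclohexene ring, bonds C5–C6 and C9–C10 in one step, by a silicon-tethered intramolecular Diels–Alder reaction of triene 13 ((E)-2-isopropyldienylsilane plus Z-ethylidene group). Protodesilylation of the resulting allylsilane then shifts the alkene to C6=C7 and releases C1–OH.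
3. Enabling feature: C1 (the O–CH shared by pyran and cyclopentane) is bonded to spiro C5, whose other ring neighbour is the vinylic C6–H. An O–Si bridge from the C1 oxygen to C6 (temporary 1-oxa-2-silacyclopentane C1–O–Si–C6–C5) therefore holds the diene on the exocyclic C5=C10 alkene, and silicon on C6 is at the same time the allylsilane that later places the C6=C7 double bond.
4. Ring order: cyclopentane (Ni-catalysed ynal cyclisation, Z-alkene) → cyclohexene with temporary oxasilolane (key step) → pyran (hetero-Diels–Alder onto the preformed arene).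
5. Stereochemistry: one carbinol centre (lipase resolution) is relayed to C5 and C10 in the key step and is then oxidised away. C5/C10 control C4′ (face of the cycloaddition), and C4′ together with C10 controls C2 and C1 (additions anti to the isobutyl group).

Key step: step 6

Assumption: hex-5-ynal is taken as the commercial starting point (it is also one oxidation away from hex-5-yn-1-ol), and CAL-B is taken to acylate the (R)-alcohol, as the empirical rule for secondary alcohols predicts.

## Route

Step 1
Reactants: 1 hex-5-ynal; 2 dimethylzinc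
Product: 3 rac-(Z)-2-ethylidenecyclopentan-1-ol
Conditions: Ni(cod)2 (10 mol%), Me2Zn (2.5 equiv), THF, 0 °C; aq. NH4Cl
Reagents that add atoms: dimethylzinc, C[Zn]C
Why: Nickel-catalysed alkylative cyclisation of an ynal with an organozinc (oxidative cyclisation to an oxanickelacyclopentene, Zn-to-Ni methyl transfer, C–C reductive elimination with retention) should close the five-membered ring and place the new methyl cis to the carbinol carbon, i.e. give the Z-alkene only; the carbinol centre is racemic at this stage.

Step 2
Reactants: 3 rac-(Z)-2-ethylidenecyclopentan-1-ol; 4 vinyl acetate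
Product: 5 (1S,2Z)-2-ethylidenecyclopentan-1-ol
Conditions: Novozym 435 (CAL-B), vinyl acetate (3 equiv), MTBE, 30 °C, run past half conversion; chromatography
Reagents that add atoms: none
Why: Lipase-catalysed kinetic resolution by irreversible transesterification should acylate the (R)-alcohol and leave (S)-5, which fixes the only stereocentre of the route that is not set by substrate control.

Step 3
Reactants: 5 (1S,2Z)-2-ethylidenecyclopentan-1-ol; 6 3-methylbut-1-yne; 7 dichlorodiisopropylsilane
Product: 10 {[(1S,2Z)-2-ethylidenecyclopentyl]oxy}diisopropyl(3-methylbut-1-yn-1-yl)silane, via lithium 3-methylbut-1-yn-1-ide 8 (not isolated), via chloro(diisopropyl)(3-methylbut-1-yn-1-yl)silane 9 (not isolated)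
Conditions: 6, n-BuLi, THF, −78 °C; 7 (1.0 equiv), −78 °C → rt; then 5, imidazole, DMF, 0 °C → rt
Reagents that add atoms: 3-methylbut-1-yne, CC(C)C#C; dichlorodiisopropylsilane, CC(C)[Si](Cl)(Cl)C(C)C
Why: Mono-alkynylation of the dichlorosilane followed by O-silylation of the secondary alcohol is the standard one-pot assembly of alkynylsilyl ether tethers and touches neither the stereocentre nor the Z-alkene.

Step 4
Reactants: 10 alkynylsilyl ether; 11 acetaldehyde
Product: 12 (3E)-4-({[(1S,2Z)-2-ethylidenecyclopentyl]oxy}diisopropylsilyl)-3-isopropylbut-3-en-2-ol (both carbinol epimers)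
Conditions: Ni(cod)2 (10 mol%), PBu3 (20 mol%), Et3B (2 equiv), MeCHO (3 equiv), toluene, rt
Reagents that add atoms: acetaldehyde, CC=O
Why: Nickel-catalysed reductive coupling of a silyl alkyne with an aldehyde (oxidative cyclisation with Ni on the Si-bearing carbon, ethyl transfer from boron, β-hydride elimination, C–H reductive elimination) should form the C–C bond at the isopropyl-bearing carbon and add H and carbon syn, so that Si ends cis to the isopropyl group; the new carbinol centre is uncontrolled and disappears in step 5.

Step 5
Reactants: 12 hydroxy vinylsilane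
Product: 13 {[(1S,2Z)-2-ethylidenecyclopentyl]oxy}diisopropyl[(1E)-2-isopropylbuta-1,3-dien-1-yl]silane
Conditions: Burgess reagent (2 equiv), benzene, 50 °C
Reagents that add atoms: none
Why: Burgess syn-elimination of the secondary allylic alcohol can only take a hydrogen from the methyl group (the other β-carbon is fully substituted), which gives the terminal vinyl group and leaves the vinylsilane geometry untouched.

Step 6
Reactants: 13 silicon-tethered triene
Product: 14 tricyclic allylsilane: cyclopentane C1–C5; new cyclohexene C5–C6(Si)–C7(iPr)=C8–C9–C10(CH3); 2,2-diisopropyl-1-oxa-2-silacyclopentane C1–O–Si–C6–C5; O on C1 cis to C6; CH3 on C10 cis to C1; C6 as either epimer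
Conditions: toluene (5 mM), BHT (cat.), sealed tube, 180 °C
Reagents that add atoms: none
Why: The step is a thermal type-1 intramolecular Diels–Alder reaction, a concerted but asynchronous [4π+2π] addition of the (E)-dienylsilane to the Z-ethylidene group, and its closest known reaction type is the silicon-tethered (temporary silicon connection) intramolecular Diels–Alder reaction of 1,3,8-nonatriene-type silyl ethers. It closes the cyclohexene ring by suprafacial–suprafacial cycloaddition (C5–C6 and C9–C10) and, through the same C5–C6 bond, the five-membered 1-oxa-2-silacyclopentane, which should be cis-fused to the cyclopentane. The spiro centre C5 is therefore controlled by the carbinol centre C1, because the O–Si tether can deliver the diene only to the alkene face syn to the C1 oxygen. The C10 centre is controlled by the Z geometry of the ethylidene group, since suprafacial addition keeps the methyl group cis to C1 on the new ring; C6 forms as either epimer (endo or exo tether) and is erased in step 7. The step needs regioselectivity (silylated diene terminus to C5, CH2 terminus to C10) and facial selectivity, both secured by the three-atom tether, and enough reactivity from an unactivated trisubstituted alkene, which is helped by intramolecularity, the gem-diisopropyl effect at silicon and the s-cis-favouring 2-isopropyl group of the diene.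

Step 7
Reactants: 14 tricyclic allylsilane
Product: 16 (1S,5R,10R)-7-isopropyl-10-methylspiro[4.5]dec-6-en-1-ol, via silyl trifluoroacetate 15 (not isolated)
Conditions: TFA (3 equiv), CH2Cl2, −20 → 0 °C; then TBAF (4 equiv), THF, rt
Reagents that add atoms: none
Why: Acid-mediated protodesilylation of the allylsilane in the SE2′ sense (proton to C8, loss of silicon from C6 through the β-silyl cation) moves the double bond to C6=C7 and fluoride then cleaves the Si–O bond; the C6 centre disappears while C1, C5 and C10 are untouched.

Step 8
Reactants: 16 spiro alcohol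
Product: 17 (5R,10R)-7-isopropyl-10-methylspiro[4.5]dec-6-en-1-one
Conditions: Dess–Martin periodinane (1.5 equiv), CH2Cl2, rt
Reagents that add atoms: none
Why: Dess–Martin oxidation of the hindered secondary alcohol gives a β,γ-unsaturated ketone that can neither epimerise nor conjugate, because C5 is quaternary.

Step 9
Reactants: 17 spiro ketone; 18 trimethylsilyl trifluoromethanesulfonate
Product: 19 trimethyl{[(5R,10R)-7-isopropyl-10-methylspiro[4.5]deca-1,6-dien-1-yl]oxy}silane
Conditions: TMSOTf (1.3 equiv), Et3N (2 equiv), CH2Cl2, 0 °C
Reagents that add atoms: trimethylsilyl trifluoromethanesulfonate, C[Si](C)(C)OS(=O)(=O)C(F)(F)F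
Why: Soft enolisation and O-silylation can only go towards C2, since C5 carries no hydrogen.

Step 10
Reactants: 20 2,4,6-trihydroxybenzaldehyde; 21 benzyl bromide
Product: 22 2,4-bis(benzyloxy)-6-hydroxybenzaldehyde
Conditions: BnBr (2.05 equiv), K2CO3 (2.2 equiv), DMF, 0 °C → rt
Reagents that add atoms: benzyl bromide, BrCc1ccccc1
Why: Williamson benzylation takes the 4-OH and one 2-OH, while the last OH is deactivated by its hydrogen bond to the formyl group.

Step 11
Reactants: 22 2,4-bis(benzyloxy)-6-hydroxybenzaldehyde; 23 di-tert-butyl dicarbonate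
Product: 24 3,5-bis(benzyloxy)-2-formylphenyl tert-butyl carbonate
Conditions: Boc2O (1.2 equiv), iPr2NEt, DMAP (cat.), THF, rt
Reagents that add atoms: di-tert-butyl dicarbonate, CC(C)(C)OC(=O)OC(=O)OC(C)(C)C
Why: DMAP-catalysed O-acylation gives the aryl carbonate that allows the quinone methide to be generated at low temperature by Boc transfer.

Step 12
Reactants: 24 aryl carbonate aldehyde; 25 isobutylmagnesium bromide; 19 silyl enol ether
Product: 28 5,7-bis(benzyloxy)-4-isobutyl-4H-chromene fused at C1=C2 to the spiro[4.5]decene (isobutyl on the C10 face), via o-quinone methide 26 (not isolated), via silyl ketal cycloadduct 27 (not isolated)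
Conditions: 24, iBuMgBr (1.0 equiv), Et2O, −78 °C; 19 (0.6 equiv), −78 °C → rt; then TsOH·H2O (10 mol%), 4 Å MS, CH2Cl2, rt
Reagents that add atoms: isobutylmagnesium bromide, CC(C)C[Mg]Br
Why: Grignard addition, Boc transfer and elimination generate the (E)-o-quinone methide, whose inverse-demand hetero-Diels–Alder reaction with the silyl enol ether should take place on the cyclopentene face of the vinylic C6–H (anti to the C10 branch) with OSiMe3 endo and the spiro ring exo, which fixes C4′; acid then eliminates Me3SiOH towards C2, the only position with a hydrogen, to give the 4H-chromene.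

Step 13
Reactants: 28 4H-chromene; 29 diiodomethane
Product: 30 cyclopropane fused across C1–C2 (CH2 on the face of C6, anti to the isobutyl group)
Conditions: Et2Zn (5 equiv), CH2I2 (10 equiv), CH2Cl2, 0 °C → rt
Reagents that add atoms: diiodomethane, ICI
Why: Furukawa–Simmons–Smith cyclopropanation should prefer the electron-rich enol ether over the hindered trialkyl alkene and deliver CH2 to the face anti to the pseudo-axial isobutyl group and the C10 branch, which sets the configuration of the future C2 quaternary centre.

Step 14
Reactants: 30 cyclopropane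
Product: 32 5,7-bis(benzyloxy) chroman with all five stereocentres of the target, via methyl ketal 31 (not isolated)
Conditions: HCl (cat., from AcCl), MeOH/CH2Cl2, 40 °C; evaporate; then Et3SiH (5 equiv), BF3·OEt2 (2 equiv), CH2Cl2, −78 → −30 °C
Reagents that add atoms: none
Why: Acid-catalysed opening of the aryloxycyclopropane by protonation of the unhindered CH2 gives the C2 methyl with retention and an oxocarbenium ion that is trapped as the methyl ketal, and Lewis-acid/silane reduction of that ketal should deliver hydride to C1 from the methyl-bearing face (anti to the axial isobutyl group and the C10 branch) to give the cis-fused chroman.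

Step 15
Reactants: 32 bis(benzyl) ether
Product: 33 5,7-dihydroxychroman
Conditions: BCl3 (6 equiv), pentamethylbenzene (6 equiv), CH2Cl2, −78 °C; MeOH quench
Reagents that add atoms: none
Why: Lewis-acid debenzylation with a non-Lewis-basic cation scavenger cleaves aryl benzyl ethers at −78 °C and should spare the trisubstituted alkene and the hindered chroman ether.

Step 16
Reactants: 33 5,7-dihydroxychroman; 34 N,N-dimethylformamide
Product: 35 CNP0121396.1 (target)
Conditions: POCl3 (5 equiv), DMF, 0 → 40 °C; then aq. NaOAc, 50 °C
Reagents that add atoms: N,N-dimethylformamide, CN(C)C=O; water, O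
Why: Vilsmeier–Haack formylation should take both free ring positions of the phloroglucinol-type arene (each ortho or para to three oxygens) under conditions that do not protonate the alkene, and hydrolysis of the bis-iminium salt gives the dialdehyde without touching any stereocentre.

## Compound list

1 | hex-5-ynal | C#CCCCC=O | starting material
2 | dimethylzinc | C[Zn]C | starting material
3 | rac-(Z)-2-ethylidenecyclopentan-1-ol | C/C=C1/CCCC1O | intermediate
4 | vinyl acetate | CC(=O)OC=C | starting material
5 | (1S,2Z)-2-ethylidenecyclopentan-1-ol | C/C=C1/CCC[C@@H]1O | intermediate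
6 | 3-methylbut-1-yne | CC(C)C#C | starting material
7 | dichlorodiisopropylsilane | CC(C)[Si](Cl)(Cl)C(C)C | starting material
8 | lithium 3-methylbut-1-yn-1-ide | [Li]C#CC(C)C | intermediate
9 | chloro(diisopropyl)(3-methylbut-1-yn-1-yl)silane | CC(C)C#C[Si](Cl)(C(C)C)C(C)C | intermediate
10 | {[(1S,2Z)-2-ethylidenecyclopentyl]oxy}diisopropyl(3-methylbut-1-yn-1-yl)silane | C/C=C1/CCC[C@@H]1O[Si](C(C)C)(C(C)C)C#CC(C)C | intermediate
11 | acetaldehyde | CC=O | starting material
12 | (3E)-4-({[(1S,2Z)-2-ethylidenecyclopentyl]oxy}diisopropylsilyl)-3-isopropylbut-3-en-2-ol (carbinol epimers) | C/C=C1/CCC[C@@H]1O[Si](C(C)C)(C(C)C)/C=C(\C(C)C)C(C)O | intermediate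
13 | {[(1S,2Z)-2-ethylidenecyclopentyl]oxy}diisopropyl[(1E)-2-isopropylbuta-1,3-dien-1-yl]silane | C/C=C1/CCC[C@@H]1O[Si](C(C)C)(C(C)C)/C=C(\C(C)C)C=C | intermediate
14 | Diels–Alder adduct, tricyclic allylsilane (O on C1 cis to C6, CH3 on C10 cis to C1, C6 epimers) | CC(C)C1=CC[C@@H](C)[C@@]23CCC[C@@H]2O[Si](C(C)C)(C(C)C)C13 | intermediate
15 | diisopropyl{[(1S,5R,10R)-7-isopropyl-10-methylspiro[4.5]dec-6-en-1-yl]oxy}silyl trifluoroacetate | O=C(O[Si](C(C)C)(C(C)C)O[C@H]1CCC[C@@]12C=C(C(C)C)CC[C@H]2C)C(F)(F)F | intermediate
16 | (1S,5R,10R)-7-isopropyl-10-methylspiro[4.5]dec-6-en-1-ol | O[C@H]1CCC[C@@]12C=C(C(C)C)CC[C@H]2C | intermediate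
17 | (5R,10R)-7-isopropyl-10-methylspiro[4.5]dec-6-en-1-one | O=C1CCC[C@@]12C=C(C(C)C)CC[C@H]2C | intermediate
18 | trimethylsilyl trifluoromethanesulfonate | C[Si](C)(C)OS(=O)(=O)C(F)(F)F | starting material
19 | trimethyl{[(5R,10R)-7-isopropyl-10-methylspiro[4.5]deca-1,6-dien-1-yl]oxy}silane | C[Si](C)(C)OC1=CCC[C@@]12C=C(C(C)C)CC[C@H]2C | intermediate
20 | 2,4,6-trihydroxybenzaldehyde | O=Cc1c(O)cc(O)cc1O | starting material
21 | benzyl bromide | BrCc1ccccc1 | starting material
22 | 2,4-bis(benzyloxy)-6-hydroxybenzaldehyde | O=Cc1c(O)cc(OCc2ccccc2)cc1OCc1ccccc1 | intermediate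
23 | di-tert-butyl dicarbonate | CC(C)(C)OC(=O)OC(=O)OC(C)(C)C | starting material
24 | 3,5-bis(benzyloxy)-2-formylphenyl tert-butyl carbonate | CC(C)(C)OC(=O)Oc1cc(OCc2ccccc2)cc(OCc2ccccc2)c1C=O | intermediate
25 | isobutylmagnesium bromide | CC(C)C[Mg]Br | starting material
26 | (6E)-3,5-bis(benzyloxy)-6-(3-methylbutylidene)cyclohexa-2,4-dien-1-one (o-quinone methide) | CC(C)C/C=C1/C(=O)C=C(OCc2ccccc2)C=C1OCc1ccccc1 | intermediate
27 | silyl ketal cycloadduct (pyran on the C6 face, isobutyl cis to OSiMe3) | CC(C)C[C@H]1c2c(OCc3ccccc3)cc(OCc3ccccc3)cc2O[C@@]2(O[Si](C)(C)C)[C@@H]1CC[C@@]21C=C(C(C)C)CC[C@H]1C | intermediate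
28 | 5,7-bis(benzyloxy)-4-isobutyl-4H-chromene fused at C1=C2 to the spiro[4.5]decene | CC(C)C[C@H]1c2c(OCc3ccccc3)cc(OCc3ccccc3)cc2OC2=C1CC[C@@]21C=C(C(C)C)CC[C@H]1C | intermediate
29 | diiodomethane | ICI | starting material
30 | cyclopropa-fused chroman (CH2 across C1–C2 on the C6 face) | CC(C)C[C@H]1c2c(OCc3ccccc3)cc(OCc3ccccc3)cc2O[C@@]23C[C@]13CC[C@@]21C=C(C(C)C)CC[C@H]1C | intermediate
31 | C1 methyl ketal with C2 methyl (C1 anomers) | CC(C)C[C@H]1c2c(OCc3ccccc3)cc(OCc3ccccc3)cc2OC2(OC)[C@@]1(C)CC[C@@]21C=C(C(C)C)CC[C@H]1C | intermediate
32 | 5,7-bis(benzyloxy) chroman (bis-benzyl ether of 33) | CC(C)C[C@H]1c2c(OCc3ccccc3)cc(OCc3ccccc3)cc2O[C@@H]2[C@@]1(C)CC[C@@]21C=C(C(C)C)CC[C@H]1C | intermediate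
33 | 5,7-dihydroxychroman (target without the two formyl groups) | CC(C)C[C@H]1c2c(O)cc(O)cc2O[C@@H]2[C@@]1(C)CC[C@@]21C=C(C(C)C)CC[C@H]1C | intermediate
34 | N,N-dimethylformamide | CN(C)C=O | starting material
35 | CNP0121396.1 | CC(C)C[C@H]1c2c(O)c(C=O)c(O)c(C=O)c2O[C@@H]2[C@@]1(C)CC[C@@]21C=C(C(C)C)CC[C@H]1C | target

## Step count and risks

Total step count: 16. Longest linear sequence: 14 steps (1–9, then 12–16); steps 10–11 make the arene partner.

Steps most likely to fail:

Step 6. The cycloaddition may stall, because a bond has to form between the silylated diene terminus and a fully substituted carbon of an unactivated trisubstituted alkene, so that diene oligomerisation or loss of silicon at 180 °C may win. The fallback sets out from 5 and comes back at 16. It replaces the C–Si tether by an O–Si–O tether to a 1-oxygenated diene, which takes the bulky silicon off the bond-forming terminus and closes a six- instead of a five-membered tether ring. Alcohol 5 is silylated with iPr2Si(OTf)2/2,6-lutidine, and the remaining Si–OTf O-silylates the dienolate of (2E)-2-isopropylbut-2-enal F1 (from a directed aldol condensation of 3-methylbutanal with acetaldehyde; Et3N), which gives the silaketal triene F2. Heating gives the cycloadduct F3 (C6–O in place of C6–Si), and HF·pyridine gives the diol F4. MnO2 oxidises only the allylic C6–OH to the enone F5. Its tosylhydrazone F6 is reduced with catecholborane and warmed with NaOAc (reductive 1,3-transposition through the allylic diazene), which moves the alkene to C6=C7 and returns 16.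

Step 12. Facial or endo/exo control in the cycloaddition may be poor, or the magnesium alkoxides may cleave the silyl enol ether before the quinone methide forms; either would scramble or lose the benzylic centre. The fallback sets out from 17 and comes back at 32, so it also replaces steps 13 and 14. It sets the benzylic centre by hydride delivery instead of by cycloaddition. Aldol addition of the lithium enolate of 17 to 3-methylbutanal gives the aldol adduct F7, and Dess–Martin oxidation gives the 1,3-diketone F8. C-Methylation (K2CO3, MeI) from the less hindered C6 face gives the 2-methyl-1,3-diketone F9. Acid-mediated condensation of F9 with commercial 3,5-bis(benzyloxy)phenol (BF3·OEt2: hemiketal at C1, Friedel–Crafts closure at the side-chain ketone) in the presence of Et3SiH should reduce the benzylic cation from the convex, methyl-bearing face and the C1 oxocarbenium ion in the same sense, which gives 32.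

Step 13. The tetrasubstituted enol ether flanked by the spiro centre and the benzylic centre may be too hindered for the zinc carbenoid, or the C6=C7 alkene may compete. The fallback sets out from 28 and comes back at 31. It brings in the methyl carbon as a thionium electrophile instead of a carbenoid. Phenylthiomethylation of the enol ether with PhSCH2Cl/ZnBr2 at −78 °C, followed by trapping of the oxocarbenium ion with methanol, gives the phenylthiomethyl ketal F10 (same facial argument as in step 13). Desulfurisation with deactivated Raney nickel gives the methyl ketal 31, which is reduced as in the second stage of step 14.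

## Further compounds

F1 | step 6 | (2E)-2-isopropylbut-2-enal | C/C=C(/C=O)C(C)C
F2 | step 6 | {[(1S,2Z)-2-ethylidenecyclopentyl]oxy}{[(1E)-2-isopropylbuta-1,3-dien-1-yl]oxy}diisopropylsilane | C/C=C1/CCC[C@@H]1O[Si](C(C)C)(C(C)C)O/C=C(\C(C)C)C=C
F3 | step 6 | silaketal cycloadduct (1,3-dioxa-2-silacyclohexane C1–O–Si–O–C6, C6 epimers) | CC(C)C1=CC[C@@H](C)[C@@]23CCC[C@@H]2O[Si](C(C)C)(C(C)C)OC13
F4 | step 6 | (1S,10R)-7-isopropyl-10-methylspiro[4.5]dec-7-ene-1,6-diol (C6 epimers) | CC(C)C1=CC[C@@H](C)[C@]2(CCC[C@@H]2O)C1O
F5 | step 6 | (1S,10R)-1-hydroxy-7-isopropyl-10-methylspiro[4.5]dec-7-en-6-one | CC(C)C1=CC[C@@H](C)[C@]2(CCC[C@@H]2O)C1=O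
F6 | step 6 | 4-methylbenzenesulfonylhydrazone of F5 | CC(C)C1=CC[C@@H](C)[C@]2(CCC[C@@H]2O)C1=NNS(=O)(=O)c1ccc(C)cc1
F7 | step 12 | 2-(1-hydroxy-3-methylbutyl)-7-isopropyl-10-methylspiro[4.5]dec-6-en-1-one (epimers at C2 and carbinol) | O=C1C(C(O)CC(C)C)CC[C@@]12C=C(C(C)C)CC[C@H]2C
F8 | step 12 | 7-isopropyl-10-methyl-2-(3-methylbutanoyl)spiro[4.5]dec-6-en-1-one | O=C1C(C(=O)CC(C)C)CC[C@@]12C=C(C(C)C)CC[C@H]2C
F9 | step 12 | 7-isopropyl-2,10-dimethyl-2-(3-methylbutanoyl)spiro[4.5]dec-6-en-1-one (C2 methyl on the C6 face) | O=C1[C@](C)(C(=O)CC(C)C)CC[C@@]12C=C(C(C)C)CC[C@H]2C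
F10 | step 13 | C1 methyl ketal with C2 phenylthiomethyl group (C1 anomers) | CC(C)C[C@H]1c2c(OCc3ccccc3)cc(OCc3ccccc3)cc2OC2(OC)[C@@]1(CSc4ccccc4)CC[C@@]21C=C(C(C)C)CC[C@H]1C
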